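**Strategy.** The 1,2-dioxane (O1, O2, C3 bearing CH2CO2Me, C4, C5, C6 bearing OMe) is cut through C4–C5 and C3–O2. C3 and C6 both carry oxygen, so C4 and C5 have like polarity and are joined by a radical. In one operation the trivalent-manganese-derived C5 radical of an acyclic β-keto ester (ketone = C6; ester = traceless activator) adds to C4 of methyl but-3-enoate, O2 is captured at C3 and the hydroperoxide closes onto C6: an aerobic [2+2+2] assembly of the ring from three achiral, acyclic pieces. Decarboxylation/methanolysis sets the anomeric ketal, resolution the absolute configuration, and Sonogashira coupling adds the enyne chain.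

Key step: step 2

Remark: ring positions in all names follow the numbering of the target (O1, O2, C3–C6), also where strict nomenclature would number otherwise; the radical key step cannot control C3, so material is racemic until step 4.

Step 1
Reactants: 1 hex-5-ynoic acid; 2 mono-tert-butyl malonate
Product: 5 tert-butyl 3-oxooct-7-ynoate, via acyl imidazolide 3 (not isolated), via acylmalonate half ester 4 (not isolated)
Conditions: CDI, THF, rt; then 2, MgCl2, Et3N, MeCN, rt; 1 M HCl work-up
Reagents that add atoms: none
Why: Claisen-type C-acylation of the magnesium enolate of the malonate half ester by the acyl imidazolide, followed by decarboxylation of the acylmalonic acid on acidic work-up, is a standard one-flask route from a carboxylic acid to a β-keto ester and leaves the terminal alkyne untouched.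

Step 2
Reactants: 5 tert-butyl 3-oxooct-7-ynoate; 6 methyl but-3-enoate
Product: 8 tert-butyl 6-hydroxy-3-(2-methoxy-2-oxoethyl)-6-(pent-4-yn-1-yl)-1,2-dioxane-5-carboxylate, via open-chain hydroperoxide 7 (not isolated)
Conditions: Mn(OAc)3·2H2O (0.2 equiv), O2 (1 atm), AcOH, 6 (8 equiv), 23 °C
Reagents that add atoms: dioxygen, O=O
Why: Trivalent manganese oxidises the enol of 5 to an electrophilic α,α-dicarbonyl radical that adds to the unsubstituted alkene terminus of 6 (C4–C5), the secondary C3 radical captures triplet O2 (C3–O2), the peroxyl radical is reduced to hydroperoxide 7 by divalent manganese (regenerating the oxidant) and 7 closes onto the ketone (O1–C6). The closest known reaction type is the Mn(OAc)3-catalysed aerobic [2+2+2] peroxycyclisation of 1,3-dicarbonyl compounds with alkenes to 1,2-dioxan-3-ols. The dioxane ring closes by 6-exo-trig addition of the hydroperoxide oxygen to the ketone carbonyl (reversible hemiketalisation), the ester carbonyl being far less electrophilic. C3 is formed in the O2 capture without control and is therefore racemic, while C5 and C6 are epimerisable and are erased (C5) or reset (C6) in step 3, so the absolute configuration is deferred to step 4. The step needs regioselective attack at C4 and chemoselectivity for the external alkene over O2 capture of the first radical and over 6-exo-dig attack on the tethered alkyne; the polarity match of an electrophilic radical with a terminal alkene, the large excess of 6 and the lower reactivity of alkynes toward electrophilic radicals should secure both.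

Step 3
Reactants: 8 tert-butyl 6-hydroxy-3-(2-methoxy-2-oxoethyl)-6-(pent-4-yn-1-yl)-1,2-dioxane-5-carboxylate
Product: 11 racemic methyl 2-[(3S*,6R*)-6-methoxy-6-(pent-4-yn-1-yl)-1,2-dioxan-3-yl]acetate, via hemiketal acid 9 (not isolated), via decarboxylated hemiketal 10 (not isolated)
Conditions: TFA, CH2Cl2, 0 °C to rt (until CO2 loss is complete); evaporate; MeOH, TsOH·H2O (cat.), rt
Reagents that add atoms: methanol, CO
Why: Acidolysis of the tert-butyl ester unmasks a β-keto acid equivalent (hemiketal in equilibrium with the γ-hydroperoxy β-keto acid) that should decarboxylate at C5, and acid-catalysed peroxyketalisation with methanol through the cyclic peroxycarbenium ion should then give the ketal under thermodynamic control, the anomeric effect placing OMe axial and both carbon substituents equatorial (OMe cis to the C3 side chain; the minor trans epimer is separated and re-equilibrated).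

Step 4
Reactants: 11 racemic methyl 2-[(3S*,6R*)-6-methoxy-6-(pent-4-yn-1-yl)-1,2-dioxan-3-yl]acetate
Product: 12 methyl 2-[(3S,6R)-6-methoxy-6-(pent-4-yn-1-yl)-1,2-dioxan-3-yl]acetate
Conditions: preparative HPLC on cellulose tris(3,5-dimethylphenylcarbamate) chiral phase, hexane/i-PrOH, rt
Reagents that add atoms: none
Why: Chromatographic resolution on a chiral stationary phase separates the two enantiomers of the cis-ketal and thereby fixes C3 as S (C6 already being R relative to it), neither centre being labile under the neutral elution conditions.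

Step 5
Reactants: 13 9-bromonon-1-ene
Product: 14 undec-1-en-10-yne
Conditions: LiC≡CH·H2NCH2CH2NH2, DMSO, 0 °C to rt
Reagents that add atoms: lithium acetylide–ethylenediamine complex, [Li]C#C.NCCN
Why: SN2 alkylation of lithium acetylide by a primary bromide in DMSO is a standard terminal-alkyne synthesis and does not touch the remote terminal alkene.

Step 6
Reactants: 14 undec-1-en-10-yne
Product: 16 (E)-1-iodoundeca-1,10-diene, via alkenylzirconocene chloride 15 (not isolated)
Conditions: Cp2Zr(H)Cl (1.05 equiv), THF, 0 °C to rt; then I2, 0 °C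
Reagents that add atoms: iodine, II
Why: Hydrozirconation adds Zr–H syn and anti-Markovnikov to the terminal alkyne (faster than to the terminal alkene with one equivalent of reagent), and iodinolysis of the C–Zr bond with retention should give the pure (E)-iodide.

Step 7
Reactants: 12 methyl 2-[(3S,6R)-6-methoxy-6-(pent-4-yn-1-yl)-1,2-dioxan-3-yl]acetate; 16 (E)-1-iodoundeca-1,10-diene
Product: 17 target
Conditions: PdCl2(PPh3)2 (3 mol %), CuI (6 mol %), Et3N, THF, rt, degassed
Reagents that add atoms: none
Why: Sonogashira coupling (zerovalent palladium formed in situ, copper acetylide transmetalation) joins C(sp)–C(sp2) with retention of the (E)-geometry, the hindered dialkyl peroxyketal should tolerate these mild conditions, and a tertiary amine in aprotic THF is too weak to open the ring by retro-oxa-Michael reaction at C3.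

**Compound list**

1 | hex-5-ynoic acid | C#CCCCC(=O)O | starting material
2 | mono-tert-butyl malonate (3-tert-butoxy-3-oxopropanoic acid) | CC(C)(C)OC(=O)CC(=O)O | starting material
3 | 1-(hex-5-ynoyl)imidazole (not isolated) | C#CCCCC(=O)n1ccnc1 | intermediate
4 | 2-(tert-butoxycarbonyl)-3-oxooct-7-ynoic acid, present as its magnesium chelate (not isolated) | C#CCCCC(=O)C(C(=O)O)C(=O)OC(C)(C)C | intermediate
5 | tert-butyl 3-oxooct-7-ynoate | C#CCCCC(=O)CC(=O)OC(C)(C)C | intermediate
6 | methyl but-3-enoate | C=CCC(=O)OC | starting material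
7 | 1-tert-butyl 6-methyl 2-(hex-5-ynoyl)-4-hydroperoxyhexanedioate (open-chain hydroperoxide, racemic, not isolated) | C#CCCCC(=O)C(CC(OO)CC(=O)OC)C(=O)OC(C)(C)C | intermediate
8 | tert-butyl 6-hydroxy-3-(2-methoxy-2-oxoethyl)-6-(pent-4-yn-1-yl)-1,2-dioxane-5-carboxylate (racemic, mixture of C5/C6 epimers) | C#CCCCC1(O)OOC(CC(=O)OC)CC1C(=O)OC(C)(C)C | intermediate
9 | 6-hydroxy-3-(2-methoxy-2-oxoethyl)-6-(pent-4-yn-1-yl)-1,2-dioxane-5-carboxylic acid (racemic, not isolated) | C#CCCCC1(O)OOC(CC(=O)OC)CC1C(=O)O | intermediate
10 | methyl 2-[6-hydroxy-6-(pent-4-yn-1-yl)-1,2-dioxan-3-yl]acetate (racemic, hemiketal epimers, not isolated) | C#CCCCC1(O)CCC(CC(=O)OC)OO1 | intermediate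
11 | racemic methyl 2-[(3S*,6R*)-6-methoxy-6-(pent-4-yn-1-yl)-1,2-dioxan-3-yl]acetate (OMe cis to CH2CO2Me; written as the pair of enantiomers) | C#CCCC[C@]1(OC)CC[C@@H](CC(=O)OC)OO1.C#CCCC[C@@]1(OC)CC[C@H](CC(=O)OC)OO1 | intermediate
12 | methyl 2-[(3S,6R)-6-methoxy-6-(pent-4-yn-1-yl)-1,2-dioxan-3-yl]acetate | C#CCCC[C@]1(OC)CC[C@@H](CC(=O)OC)OO1 | intermediate
13 | 9-bromonon-1-ene | C=CCCCCCCCBr | starting material
14 | undec-1-en-10-yne | C=CCCCCCCCC#C | intermediate
15 | chlorobis(cyclopentadienyl)[(E)-undeca-1,10-dien-1-yl]zirconium (not isolated) | C=CCCCCCCC/C=C/[Zr](Cl)(C1C=CC=C1)C1C=CC=C1 | intermediate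
16 | (E)-1-iodoundeca-1,10-diene | C=CCCCCCCC/C=C/I | intermediate
17 | methyl 2-[(3S,6R)-6-[(E)-hexadeca-6,15-dien-4-yn-1-yl]-6-methoxy-1,2-dioxan-3-yl]acetate | C=CCCCCCCC/C=C/C#CCCC[C@]1(OC)CC[C@@H](CC(=O)OC)OO1 | target

**Total step count:** 7. **Longest linear sequence:** 5 steps (steps 1, 2, 3, 4, 7).

**Steps most likely to fail**

1. Step 2 (key step). Risk: the manganese-bound radical of 5 is intercepted by O2 (α-oxygenation) or by the tethered alkyne (6-exo-dig carbocyclisation) before it reaches the weakly nucleophilic monosubstituted alkene. The fallback is polar, needs no radical, sets out from 5 and returns at 11. Compound 5 is C-alkylated with methyl (E)-4-bromobut-2-enoate (K2CO3, acetone) to 1-tert-butyl 6-methyl (E)-2-(hex-5-ynoyl)hex-4-enedioate F1. TFA, then warming in toluene, removes the tert-butyl ester and CO2 to give methyl (E)-6-oxoundec-2-en-10-ynoate F2. Urea–H2O2 with catalytic Sc(OTf)3 in MeOH converts the ketone into methyl (E)-6-hydroperoxy-6-methoxyundec-2-en-10-ynoate F3. Catalytic Et2NH in CF3CH2OH closes the ring by 6-exo oxa-Michael addition, and TsOH/MeOH equilibration of the ketal centre then delivers 11.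

2. Step 3. Risk: acid ionises the peroxyhemiketal faster than CO2 is lost (dehydration or fragmentation of the ring), or decarboxylation stalls because ring-opening to the keto acid is slow. The fallback replaces acidolysis by fluoride-triggered unmasking, sets out from 1 and returns at 10. Compound 1 is converted as in step 1, but with mono[2-(trimethylsilyl)ethyl] malonate, into 2-(trimethylsilyl)ethyl 3-oxooct-7-ynoate F4. The key step applied to F4 gives 2-(trimethylsilyl)ethyl 6-hydroxy-3-(2-methoxy-2-oxoethyl)-6-(pent-4-yn-1-yl)-1,2-dioxane-5-carboxylate F5. TBAF buffered with AcOH (THF, 0 °C) fragments the silylethyl ester, and the liberated acid decarboxylates near neutral pH to 10, which is methanolysed (MeOH, TsOH) to 11 as in the second half of step 3.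

3. Step 4. Risk: insufficient discrimination of the two enantiomers on the chiral phase (no chromophore, few binding handles), which limits throughput. The fallback is a covalent resolution that sets out from 11 and returns at 12. Compound 11 is transketalised with (1R,2S,5R)-menthol (TsOH cat., CH2Cl2, 4 Å molecular sieves) through the same peroxycarbenium ion. The two cis menthyl peroxyketals are diastereomers and should be separable on silica, a known principle for resolving peroxides as perketals of chiral alcohols. Methyl 2-[(3S,6R)-6-{[(1R,2S,5R)-2-isopropyl-5-methylcyclohexyl]oxy}-6-(pent-4-yn-1-yl)-1,2-dioxan-3-yl]acetate F6 is kept, and methyl 2-[(3R,6S)-6-{[(1R,2S,5R)-2-isopropyl-5-methylcyclohexyl]oxy}-6-(pent-4-yn-1-yl)-1,2-dioxan-3-yl]acetate F7 is discarded. F6 is returned to 12 by exchange in MeOH/TsOH, which leaves C3 untouched and sets C6 again under anomeric control.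

**Further compounds**

F1 | step 2 | 1-tert-butyl 6-methyl (E)-2-(hex-5-ynoyl)hex-4-enedioate | C#CCCCC(=O)C(C/C=C/C(=O)OC)C(=O)OC(C)(C)C
F2 | step 2 | methyl (E)-6-oxoundec-2-en-10-ynoate | C#CCCCC(=O)CC/C=C/C(=O)OC
F3 | step 2 | methyl (E)-6-hydroperoxy-6-methoxyundec-2-en-10-ynoate | C#CCCCC(OC)(OO)CC/C=C/C(=O)OC
F4 | step 3 | 2-(trimethylsilyl)ethyl 3-oxooct-7-ynoate | C#CCCCC(=O)CC(=O)OCC[Si](C)(C)C
F5 | step 3 | 2-(trimethylsilyl)ethyl 6-hydroxy-3-(2-methoxy-2-oxoethyl)-6-(pent-4-yn-1-yl)-1,2-dioxane-5-carboxylate | C#CCCCC1(O)OOC(CC(=O)OC)CC1C(=O)OCC[Si](C)(C)C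
F6 | step 4 | methyl 2-[(3S,6R)-6-{[(1R,2S,5R)-2-isopropyl-5-methylcyclohexyl]oxy}-6-(pent-4-yn-1-yl)-1,2-dioxan-3-yl]acetate | C#CCCC[C@]1(O[C@@H]2C[C@H](C)CC[C@H]2C(C)C)CC[C@@H](CC(=O)OC)OO1
F7 | step 4 | methyl 2-[(3R,6S)-6-{[(1R,2S,5R)-2-isopropyl-5-methylcyclohexyl]oxy}-6-(pent-4-yn-1-yl)-1,2-dioxan-3-yl]acetate | C#CCCC[C@@]1(O[C@@H]2C[C@H](C)CC[C@H]2C(C)C)CC[C@H](CC(=O)OC)OO1
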